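## Retrosynthetic overview

1. 20 ⇒ 17: the succinimide ring is closed last by C16–N bond formation; a carboxamide nitrogen, unmasked from a nitrile, displaces the oxazolidinone auxiliary.
2. 17 ⇒ 10 + 14: the C12–C13 bond and both side-chain stereocentres come from an Evans syn-aldol.
3. 10 ⇒ 4: the sclareolide lactone is opened to a Weinreb amide, dehydrated to the C8=C17 olefin and reduced to the aldehyde.
4. 4 ⇒ 2 ⇒ 1: the C18–O bond comes from undirected iridium-catalysed C–H borylation/oxidation of the only equatorial methyl (new); the C2–Cl bond from radical C–H chlorination.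
5. Ring order: rings A and B are bought intact in (+)-sclareolide 1, its lactone ring is sacrificed, and the succinimide ring is formed last.

Assumption: the N-chloroamide of step 1 and the platinum hydration catalyst of step 8 are bought as catalogue reagents; atoms carry labdane numbering (C18 = equatorial 4α carbon, C19 = axial 4β methyl, C20 = methyl on C10, C17 = methyl or methylene on C8).

## Route

Step 1
Reactants: 1 (+)-sclareolide
Product: 2 2α-chlorosclareolide
Conditions: N-chloroamide (1.2 equiv), Cs2CO3 (1 equiv), PhH, visible light, 55 °C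
Reagents that add atoms: N-tert-butyl-N-chloro-3,5-bis(trifluoromethyl)benzamide, CC(C)(C)N(Cl)C(=O)c1cc(cc(c1)C(F)(F)F)C(F)(F)F
Why: Amidyl-radical chain C–H chlorination: the bulky electrophilic amidyl radical abstracts hydrogen at C2, the least hindered methylene farthest from the electron-withdrawing lactone, and the C2 radical takes chlorine on the α face (the β face is screened by the syn-axial C19 and C20 methyls), giving the equatorial 2α-chloride.

Step 2
Reactants: 2 2α-chlorosclareolide
Product: 4 2α-chloro-C18-hydroxysclareolide, via pinacol boronate 3 (not isolated)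
Conditions: [Ir(cod)OMe]2 (5 mol %), 2-methyl-1,10-phenanthroline (10 mol %), B2pin2 (2 equiv), cyclooctane, 100 °C; then NaBO3·4H2O, THF/H2O, rt
Reagents that add atoms: sodium perborate (used as NaBO3·4H2O), [Na+].[O-]OB=O
Why: Proposed new method: undirected iridium-catalysed C(sp3)–H borylation of a neopentylic methyl group of a polycyclic terpenoid lactone, telescoped with B-to-O oxidation as a net C18–H hydroxylation — the trivalent iridium tris(boryl) species carrying 2-methylphenanthroline cleaves C–H bonds through a crowded four-centre transition state that accepts only primary C–H bonds of unstrained alkanes (ring CH2 groups are inert, hence cyclooctane as solvent), and of the four methyls of 2 the axial C19 and C20 are mutually syn-axial, axial C17 is syn-axial to C20 and geminal to the lactone oxygen, whereas C18 is the only equatorial methyl and lies on the open α edge far from the chloride, so borylation there differentiates the two C4 methyls and fixes C4 (CH2O α, CH3 β) before perborate replaces boron by oxygen; the closest known reaction type is iridium/phenanthroline-catalysed borylation of primary alkyl C–H bonds with the substrate as limiting reagent followed by boronate oxidation, which to my knowledge has not been shown for a methyl on a quaternary ring carbon of such a scaffold.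

Step 3
Reactants: 4 2α-chloro-C18-hydroxysclareolide
Product: 5 N-methoxy-N-methyl 2α-chloro-8α,18-dihydroxy-13,14,15,16-tetranorlabdan-12-amide
Conditions: MeNH(OMe)·HCl (4 equiv), AlMe3 (4 equiv), CH2Cl2, 0 °C to rt; aq. potassium sodium tartrate
Reagents that add atoms: N,O-dimethylhydroxylamine hydrochloride, CNOC.Cl
Why: Weinreb aminolysis of the γ-lactone by the aluminium amide (acyl–oxygen cleavage) frees the tertiary C8 alcohol and touches no stereocentre.

Step 4
Reactants: 5 N-methoxy-N-methyl 2α-chloro-8α,18-dihydroxy-13,14,15,16-tetranorlabdan-12-amide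
Product: 8 N-methoxy-N-methyl 2α-chloro-18-(triethylsilyloxy)-13,14,15,16-tetranorlabd-8(17)-en-12-amide, via silyl ether 6 (not isolated), via chlorosulfite 7 (not isolated)
Conditions: TESCl (1.1 equiv), pyridine, DMAP (cat.), CH2Cl2, 0 °C; then SOCl2 (2 equiv), −78 °C
Reagents that add atoms: chlorotriethylsilane, CC[Si](Cl)(CC)CC
Why: Selective silylation of the primary alcohol is followed by pyridine-mediated E2 dehydration of the tertiary chlorosulfite; the C8–O bond is equatorial, so no ring hydrogen is antiperiplanar to it and only a C17 methyl hydrogen can be, which favours the exocyclic olefin.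

Step 5
Reactants: 8 N-methoxy-N-methyl 2α-chloro-18-(triethylsilyloxy)-13,14,15,16-tetranorlabd-8(17)-en-12-amide
Product: 10 2α-chloro-18-(triethylsilyloxy)-13,14,15,16-tetranorlabd-8(17)-en-12-al, via aluminium hemiaminal 9 (not isolated)
Conditions: i-Bu2AlH (1.5 equiv), THF, −78 °C; aq. potassium sodium tartrate
Reagents that add atoms: none
Why: Weinreb amide reduction: hydride adds once and the chelated aluminium hemiaminal survives until hydrolysis, so there is no over-reduction, and C9 is β to the carbonyl and cannot epimerise.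

Step 6
Reactants: 11 3-cyanopropanoic acid; 12 (R)-4-benzyl-1,3-oxazolidin-2-one
Product: 14 (R)-4-benzyl-3-(3-cyanopropanoyl)-1,3-oxazolidin-2-one, via mixed anhydride 13 (not isolated)
Conditions: PivCl, Et3N, THF, −20 °C; then LiCl, 12, −20 °C to rt
Reagents that add atoms: none
Why: Mixed-anhydride N-acylation of the oxazolidinone under LiCl/Et3N activation; the nitrile serves as a latent carboxamide that cannot cyclise prematurely, and no stereocentre is touched.

Step 7
Reactants: 10 2α-chloro-18-(triethylsilyloxy)-13,14,15,16-tetranorlabd-8(17)-en-12-al; 14 (R)-4-benzyl-3-(3-cyanopropanoyl)-1,3-oxazolidin-2-one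
Product: 17 (12S,13R) syn-aldol adduct carrying CH2CN on C13 and the acyl oxazolidinone as C16, via boron enolate 15 (not isolated), via boron aldolate 16 (not isolated)
Conditions: 14, Bu2BOTf (1.2 equiv), i-Pr2NEt (1.4 equiv), CH2Cl2, −78 to 0 °C; then 10, −78 to 0 °C; pH 7 buffer, MeOH, 30% H2O2, 0 °C
Reagents that add atoms: none
Why: Evans syn-aldol: the Z dibutylboron enolate reacts through a closed Zimmerman–Traxler chair with the auxiliary carbonyl turned away, the (R)-benzyl group blocks one enolate face, and this sets C13 (R) and C12 (S) under reagent control irrespective of the remote C9 centre.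

Step 8
Reactants: 17 (12S,13R) syn-aldol adduct
Product: 20 haterumaimide J, via carboxamide 18 (not isolated), via silyl imide 19 (not isolated)
Conditions: [PtH(PMe2OH)(PMe2O)2H] (5 mol %), EtOH/H2O 4:1, 80 °C; then Et3N (1.5 equiv), 50 °C; then 1 M HCl, THF, rt
Reagents that add atoms: water, O
Why: Ghaffar–Parkins nitrile hydration on divalent platinum under neutral conditions gives the carboxamide, whose nitrogen attacks the activated N-acyloxazolidinone carbonyl C16 (5-exo-trig acyl transfer, C16–N bond) to expel the auxiliary and close the succinimide without touching C12 or C13, and dilute acid then cleaves the silyl ether.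

## Compound list

1 | (+)-sclareolide, (3aR,5aS,9aS,9bR)-3a,6,6,9a-tetramethyldecahydronaphtho[2,1-b]furan-2(1H)-one | C[C@@]12CC[C@H]3C(C)(C)CCC[C@]3(C)[C@H]1CC(=O)O2 | starting material
2 | 2α-chlorosclareolide (equatorial Cl at C2) | C[C@@]12CC[C@H]3C(C)(C)C[C@H](Cl)C[C@]3(C)[C@H]1CC(=O)O2 | intermediate
3 | 2α-chloro-18-(pinacolboryl)sclareolide, Bpin on the equatorial 4α-CH2 (not isolated) | C[C@@]12CC[C@H]3[C@](C)(CB4OC(C)(C)C(C)(C)O4)C[C@H](Cl)C[C@]3(C)[C@H]1CC(=O)O2 | intermediate
4 | 2α-chloro-C18-hydroxysclareolide (4α-CH2OH, 4β-CH3) | C[C@@]12CC[C@H]3[C@](C)(CO)C[C@H](Cl)C[C@]3(C)[C@H]1CC(=O)O2 | intermediate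
5 | N-methoxy-N-methyl 2α-chloro-8α,18-dihydroxy-13,14,15,16-tetranorlabdan-12-amide | C[C@@]1(O)CC[C@H]2[C@](C)(CO)C[C@H](Cl)C[C@]2(C)[C@H]1CC(=O)N(C)OC | intermediate
6 | C18-O-triethylsilyl ether of 5, tertiary C8–OH free (not isolated) | C[C@@]1(O)CC[C@H]2[C@](C)(CO[Si](CC)(CC)CC)C[C@H](Cl)C[C@]2(C)[C@H]1CC(=O)N(C)OC | intermediate
7 | C8-O-chlorosulfite of 6 (not isolated) | C[C@@]1(OS(=O)Cl)CC[C@H]2[C@](C)(CO[Si](CC)(CC)CC)C[C@H](Cl)C[C@]2(C)[C@H]1CC(=O)N(C)OC | intermediate
8 | N-methoxy-N-methyl 2α-chloro-18-(triethylsilyloxy)-13,14,15,16-tetranorlabd-8(17)-en-12-amide | C=C1CC[C@H]2[C@](C)(CO[Si](CC)(CC)CC)C[C@H](Cl)C[C@]2(C)[C@H]1CC(=O)N(C)OC | intermediate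
9 | C12 O-diisobutylaluminium N-methoxy-N-methyl hemiaminal of 8 (not isolated) | C=C1CC[C@H]2[C@](C)(CO[Si](CC)(CC)CC)C[C@H](Cl)C[C@]2(C)[C@H]1CC(O[Al](CC(C)C)CC(C)C)N(C)OC | intermediate
10 | 2α-chloro-18-(triethylsilyloxy)-13,14,15,16-tetranorlabd-8(17)-en-12-al | C=C1CC[C@H]2[C@](C)(CO[Si](CC)(CC)CC)C[C@H](Cl)C[C@]2(C)[C@H]1CC=O | intermediate
11 | 3-cyanopropanoic acid | N#CCCC(=O)O | starting material
12 | (R)-4-benzyl-1,3-oxazolidin-2-one | O=C1OC[C@@H](Cc2ccccc2)N1 | starting material
13 | 3-cyanopropanoic pivalic anhydride (not isolated) | N#CCCC(=O)OC(=O)C(C)(C)C | intermediate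
14 | (R)-4-benzyl-3-(3-cyanopropanoyl)-1,3-oxazolidin-2-one | N#CCCC(=O)N1[C@H](Cc2ccccc2)COC1=O | intermediate
15 | Z dibutylboron enolate of 14 (not isolated) | N#CC/C=C(\OB(CCCC)CCCC)N1[C@H](Cc2ccccc2)COC1=O | intermediate
16 | C12-O-dibutylboryl aldolate of 17 (not isolated) | C=C1CC[C@H]2[C@](C)(CO[Si](CC)(CC)CC)C[C@H](Cl)C[C@]2(C)[C@H]1C[C@H](OB(CCCC)CCCC)[C@@H](CC#N)C(=O)N1[C@H](Cc2ccccc2)COC1=O | intermediate
17 | (R)-4-benzyl-3-[(2R,3S)-2-(cyanomethyl)-3-hydroxy-4-(decalinyl)butanoyl]oxazolidin-2-one, decalinyl = C9 of the 2α-chloro-18-(triethylsilyloxy)-8(17)-ene bicycle; (12S,13R) | C=C1CC[C@H]2[C@](C)(CO[Si](CC)(CC)CC)C[C@H](Cl)C[C@]2(C)[C@H]1C[C@H](O)[C@@H](CC#N)C(=O)N1[C@H](Cc2ccccc2)COC1=O | intermediate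
18 | primary carboxamide from 17, CH2CONH2 on C13 (not isolated) | C=C1CC[C@H]2[C@](C)(CO[Si](CC)(CC)CC)C[C@H](Cl)C[C@]2(C)[C@H]1C[C@H](O)[C@@H](CC(N)=O)C(=O)N1[C@H](Cc2ccccc2)COC1=O | intermediate
19 | C18-O-triethylsilyl haterumaimide J (not isolated) | C=C1CC[C@H]2[C@](C)(CO[Si](CC)(CC)CC)C[C@H](Cl)C[C@]2(C)[C@H]1C[C@H](O)[C@H]1CC(=O)NC1=O | intermediate
20 | haterumaimide J | C=C1CC[C@H]2[C@](C)(CO)C[C@H](Cl)C[C@]2(C)[C@H]1C[C@H](O)[C@H]1CC(=O)NC1=O | target

## Step count and risk

Total step count: 8. Longest linear sequence: 7 (1 → 2 → 4 → 5 → 8 → 10 → 17 → 20; step 6 is a one-step side branch).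

**Step 2 (the new C18–H hydroxylation).** It may fail through no turnover at a neopentylic methyl, competing borylation at C17 (primary C–H β to the lactone oxygen), or loss of the secondary chloride under the iridium/borane conditions. The fallback uses known reaction types only, sets out from 1 and comes back at 4. An engineered P450 BM3 variant (whole cells, air) hydroxylates 1 at C3 to give 3β-hydroxysclareolide F1. Dehydrogenative silylation (Et2SiH2, [Ir(cod)OMe]2 cat.) gives 3β-(diethylsilyloxy)sclareolide F2. Hydroxyl-directed iridium-catalysed γ-C–H silylation ([Ir(cod)OMe]2, 3,4,7,8-tetramethyl-1,10-phenanthroline, norbornene, THF, 120 °C) closes onto the equatorial methyl to give the C3-O/C18 oxasilolane F3. Tamao–Fleming oxidation (H2O2, KHCO3, MeOH/THF) gives 3β,18-dihydroxysclareolide F4. Primary-selective acetylation (Ac2O, collidine, −20 °C) gives 18-acetoxy-3β-hydroxysclareolide F5. PhOC(S)Cl/DMAP/pyridine gives the phenyl thionocarbonate F6, and Barton–McCombie deoxygenation (Bu3SnH, AIBN, PhMe, 110 °C) gives 18-acetoxysclareolide F7. The chlorination of step 1, with the acetate deactivating the C18 and C3 hydrogens, gives 18-acetoxy-2α-chlorosclareolide F8, and K2CO3/MeOH followed by mild acid returns 4.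

**Step 8 (hydration/imide closure/desilylation in one flask).** The C12 hydroxyl may compete (imino-lactone from the nitrile, or N-to-O acyl shift onto the oxazolidinone), and C13 may epimerise under base. The fallback sets out from 17 and comes back at 19, then 20. It removes the auxiliary first and closes the ring by carboxyl activation instead of auxiliary displacement. LiOH/H2O2 (THF/H2O, 0 °C) gives the (12S,13R) hydroxy nitrile acid F10. The same platinum-catalysed hydration gives the succinamic acid F11. Carbodiimide cyclodehydration (EDC·HCl, HOBt, i-Pr2NEt, CH2Cl2) gives 19, and 1 M HCl/THF gives 20.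

**Step 4 (one-pot silylation/dehydration).** The elimination may give endocyclic olefins beside 8. The fallback sets out from 5 and comes back at 8. It does not fight the regiochemistry of the elimination: 6 is isolated and dehydrated by a thermal syn-elimination (Burgess reagent, PhMe, 50 °C), and the trisubstituted Δ7 olefin F9 in the mixture is then moved to the exocyclic position. This uses the known photoredox/chromium contra-thermodynamic positional isomerisation (for example [Ir(dF(CF3)ppy)2(5,5'-d(CF3)bpy)]PF6, CrCl2, a hindered pyridine base, MeOH, blue light). In it the allyl radical formed at C17 is captured by divalent chromium and protonated at C7, converging on 8, which is itself inert to these conditions.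

## Further compounds

F1 | step 2 | 3β-hydroxysclareolide | C[C@@]12CC[C@H]3C(C)(C)[C@@H](O)CC[C@]3(C)[C@H]1CC(=O)O2
F2 | step 2 | 3β-(diethylsilyloxy)sclareolide | C[C@@]12CC[C@H]3C(C)(C)[C@@H](O[SiH](CC)CC)CC[C@]3(C)[C@H]1CC(=O)O2
F3 | step 2 | C3-O/C18 diethyl oxasilolane of sclareolide | C[C@@]12CC[C@H]3[C@]4(C)C[Si](CC)(CC)O[C@H]4CC[C@]3(C)[C@H]1CC(=O)O2
F4 | step 2 | 3β,18-dihydroxysclareolide | C[C@@]12CC[C@H]3[C@](C)(CO)[C@@H](O)CC[C@]3(C)[C@H]1CC(=O)O2
F5 | step 2 | 18-acetoxy-3β-hydroxysclareolide | C[C@@]12CC[C@H]3[C@](C)(COC(C)=O)[C@@H](O)CC[C@]3(C)[C@H]1CC(=O)O2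
F6 | step 2 | 18-acetoxy-3β-(phenoxythiocarbonyloxy)sclareolide | C[C@@]12CC[C@H]3[C@](C)(COC(C)=O)[C@@H](OC(=S)Oc4ccccc4)CC[C@]3(C)[C@H]1CC(=O)O2
F7 | step 2 | 18-acetoxysclareolide | C[C@@]12CC[C@H]3[C@](C)(COC(C)=O)CCC[C@]3(C)[C@H]1CC(=O)O2
F8 | step 2 | 18-acetoxy-2α-chlorosclareolide | C[C@@]12CC[C@H]3[C@](C)(COC(C)=O)C[C@H](Cl)C[C@]3(C)[C@H]1CC(=O)O2
F9 | step 4 | Δ7 (endocyclic) isomer of 8 | CC1=CC[C@H]2[C@](C)(CO[Si](CC)(CC)CC)C[C@H](Cl)C[C@]2(C)[C@H]1CC(=O)N(C)OC
F10 | step 8 | (12S,13R) hydroxy nitrile acid, CO2H as C16 | C=C1CC[C@H]2[C@](C)(CO[Si](CC)(CC)CC)C[C@H](Cl)C[C@]2(C)[C@H]1C[C@H](O)[C@@H](CC#N)C(=O)O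
F11 | step 8 | (12S,13R) succinamic acid, CH2CONH2 on C13 | C=C1CC[C@H]2[C@](C)(CO[Si](CC)(CC)CC)C[C@H](Cl)C[C@]2(C)[C@H]1C[C@H](O)[C@@H](CC(N)=O)C(=O)O
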